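**Assumption:** Gustastatin (the target) has no stereocentres, so there is no configuration to set or protect. 4-Hydroxy-2-methoxybenzoic acid and 4-methoxysalicylic acid are taken as commercial.

## Retrosynthetic overview
1. Disconnect the depside (aryl ester) bond to two benzoic acid halves: ring A, a 2-OBn-4-OMe-6-(2-oxoheptyl)benzoic acid, and ring B, a methyl 4-hydroxy-2-methoxy-6-(2-oxoheptyl)benzoate phenol.
2. **Key step, in bold contrast to lateral lithiation or polyketide-type aromatisation:** each 2-oxoheptyl chain is installed in one step by carboxylate-directed Ru(II) C–H acylmethylation of a commercial benzoic acid. The coupling partner is β-keto sulfoxonium ylide **3**, made from methyl hexanoate, and the only by-product is DMSO.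
3. Both rings come ready-made from commercial benzoic acids, so no ring is built. The C–H step works at the only free ortho position of each acid.
4. Ring A's 2-OH is carried as a benzyl ether through the esterification and removed by hydrogenolysis in the last step.

## Route

**Step 1**
Reactants: **1** methyl hexanoate; **2** trimethylsulfoxonium iodide
Product: **3** 1-(dimethyloxo-λ6-sulfanylidene)heptan-2-one (hexanoyl sulfoxonium ylide)
Conditions: t-BuOK (2.5 equiv), THF, 65 °C
Reagents that add atoms: trimethylsulfoxonium iodide, C[S+](C)(C)=O.[I-] (reactant **2**)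
Why: Corey–Chaykovsky acylation of the sulfoxonium ylide by an ester; the second equivalent of ylide deprotonates the product and drives the reaction. No stereocentre is formed.

**Step 2**
Reactants: **4** 4-hydroxy-2-methoxybenzoic acid; **3**
Product: **5** 4-hydroxy-2-methoxy-6-(2-oxoheptyl)benzoic acid
Conditions: [RuCl2(p-cymene)]2 (5 mol%), AgSbF6 (20 mol%), NaOAc (1 equiv), 1,2-DCE, 100 °C, then cold dilute HCl work-up
Reagents that add atoms: none beyond **3**
Why: Carboxylate-directed Ru(II) C–H activation (C–H acylmethylation with a sulfoxonium ylide) occurs at C6, the only free ortho C–H, via a Ru carbene/migratory insertion and protodemetalation that releases DMSO; the free phenol and the isocoumarin side reaction are the extension beyond the precedented benzoic acid cases.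

**Step 3**
Reactants: **5**; **6** trimethylsilyldiazomethane
Product: **7** methyl 4-hydroxy-2-methoxy-6-(2-oxoheptyl)benzoate
Conditions: TMSCHN2 (1.2 equiv), MeOH/PhMe, 0 °C to rt
Reagents that add atoms: TMSCHN2, C[Si](C)(C)[CH-][N+]#N (supplies CH3)
Why: TMSCHN2 methylates the carboxylic acid (pKa ~3.5) selectively over the phenol (pKa ~10), and it works on hindered 2,6-disubstituted benzoic acids where Fischer esterification fails.

**Step 4**
Reactants: **8** 2-hydroxy-4-methoxybenzoic acid; **9** benzyl bromide
Product: **10** benzyl 2-(benzyloxy)-4-methoxybenzoate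
Conditions: BnBr (2.3 equiv), K2CO3, DMF, 60 °C
Reagents that add atoms: BnBr, BrCc1ccccc1
Why: Williamson O-alkylation of both the phenol and the carboxylate protects ring A's 2-OH as a benzyl ether.

**Step 5**
Reactant: **10**
Product: **11** 2-(benzyloxy)-4-methoxybenzoic acid
Conditions: NaOH, EtOH/H2O, reflux; then 1 M HCl
Reagents that add atoms: none
Why: Saponification removes the benzyl ester (the aryl benzyl ether is inert to base), giving the directing-group acid.

**Step 6**
Reactants: **11**; **3**
Product: **12** 2-(benzyloxy)-4-methoxy-6-(2-oxoheptyl)benzoic acid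
Conditions: [RuCl2(p-cymene)]2 (5 mol%), AgSbF6 (20 mol%), NaOAc (1 equiv), 1,2-DCE, 100 °C; cold acidic work-up
Reagents that add atoms: none beyond **3**
Why: The same carboxylate-directed Ru(II) C–H acylmethylation; the 2-OBn blocks one ortho position, so C6 is the only site, and the NaOAc buffer limits acid-promoted closure to the isocoumarin.

**Step 7**
Reactants: **12**; **7**
Product: **13** aryl ester, "benzyl-gustastatin" (ring A 2-OBn, ring B methyl ester)
Conditions: DCC (1.5 equiv), DMAP (0.5 equiv), DMAP·HCl (0.5 equiv), CH2Cl2, 0 °C to rt
Reagents that add atoms: none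
Why: Steglich esterification of the hindered acid with the phenol gives the depside bond; the phenol of **7** is the only free nucleophile and the ketones do not react.

**Step 8**
Reactant: **13**
Product: **14** Gustastatin
Conditions: H2 (1 atm), 10% Pd/C, EtOAc, rt
Reagents that add atoms: none (H2 only)
Why: Hydrogenolysis cleaves the aryl benzyl ether to release the salicylate OH, which is H-bonded to the ester carbonyl; the alkyl ketones, aryl ester, methyl ester and OMe groups survive.

## Compound list
1 | methyl hexanoate | CCCCCC(=O)OC | starting material
2 | trimethylsulfoxonium iodide | C[S+](C)(C)=O.[I-] | starting material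
3 | hexanoyl dimethylsulfoxonium ylide | CCCCCC(=O)[CH-][S+](C)(C)=O | intermediate
4 | 4-hydroxy-2-methoxybenzoic acid | COc1cc(O)ccc1C(=O)O | starting material
5 | 4-hydroxy-2-methoxy-6-(2-oxoheptyl)benzoic acid | CCCCCC(=O)Cc1cc(O)cc(OC)c1C(=O)O | intermediate
6 | trimethylsilyldiazomethane | C[Si](C)(C)[CH-][N+]#N | starting material (reagent)
7 | methyl 4-hydroxy-2-methoxy-6-(2-oxoheptyl)benzoate | CCCCCC(=O)Cc1cc(O)cc(OC)c1C(=O)OC | intermediate
8 | 2-hydroxy-4-methoxybenzoic acid | COc1ccc(C(=O)O)c(O)c1 | starting material
9 | benzyl bromide | BrCc1ccccc1 | starting material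
10 | benzyl 2-(benzyloxy)-4-methoxybenzoate | COc1ccc(C(=O)OCc2ccccc2)c(OCc2ccccc2)c1 | intermediate
11 | 2-(benzyloxy)-4-methoxybenzoic acid | COc1ccc(C(=O)O)c(OCc2ccccc2)c1 | intermediate
12 | 2-(benzyloxy)-4-methoxy-6-(2-oxoheptyl)benzoic acid | CCCCCC(=O)Cc1cc(OC)cc(OCc2ccccc2)c1C(=O)O | intermediate
13 | benzyl-protected depside | CCCCCC(=O)Cc1cc(OC)cc(OCc2ccccc2)c1C(=O)Oc1cc(CC(=O)CCCCC)c(C(=O)OC)c(OC)c1 | intermediate
14 | Gustastatin (achiral) | CCCCCC(=O)Cc1cc(OC)cc(O)c1C(=O)Oc1cc(CC(=O)CCCCC)c(C(=O)OC)c(OC)c1 | target

## Totals
**Total steps:** 8. **Longest linear sequence:** 5 steps (8 → 10 → 11 → 12 → 13 → 14); the ring B branch, ylide → 5 → 7 → coupling, is also 3 steps before the coupling.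

## Three steps most likely to fail, with fallbacks
1. **Step 2 (C–H acylmethylation of ring B with the free 4-OH, and isocoumarin formation).**
   - Risks: O–H insertion of the ylide by phenol or carboxylic acid, and acid-promoted closure to the 3-pentylisocoumarin.
   - Fallback: abandon C–H activation for this ring. Lateral lithiation (2.2 equiv LDA) of methyl 4-benzyloxy-2-methoxy-6-methylbenzoate, quench with N-methoxy-N-methylhexanamide, then H2/Pd-C gives **7**.
2. **Step 6 (C–H acylmethylation of the hindered 2-OBn acid).**
   - Risks: low conversion and isocoumarin by-product.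
   - Fallback: build the side chain by lateral lithiation of methyl 2-benzyloxy-4-methoxy-6-methylbenzoate with 1,2-epoxyheptane, giving the secondary alcohol; protect it as the TBS ether and hydrolyse the ester to give the acid with a masked ketone.
3. **Step 7 (hindered esterification, with intramolecular enol-lactonisation of the activated acid to the isocoumarin).**
   - Fallback: use the TBS-masked-alcohol acid from fallback 2 in the coupling, so no enolisable ketone is present during activation, then remove TBS with TBAF and oxidise with Dess–Martin periodinane before the final hydrogenolysis.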